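**Retrosynthetic overview**

- Feature: in the butenolide ring (O1, C2 carbonyl, C3–OMe, C4–aryl, C5), C5 carries a methyl ester and a benzylic CH2. Once the C4–aryl bond is cut back to a C4 enol, C4 is at the carboxyl oxidation level, so C5 is the central carbon of a 2-benzyltartronate diester and O1–C2–C3 is a methoxyacetate on its hydroxyl.
- Late stage: the C4–aryl bond comes from Suzuki coupling of the C4 enol triflate with the benzyl-protected catechol boronic acid, followed by desilylation and debenzylation.
- Key disconnection: the C3–C4 bond, by a group-selective Dieckmann closure of the methoxyacetate enolate onto one of the two methyl esters. This closes the butenolide and fixes C5.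
- Precursor: C-benzylation of dimethyl 2-(methoxyacetoxy)malonate with the (3R)-chromanylmethyl bromide.
- Ring order: the chroman ring first (propargyl ether Claisen/electrocyclization from methyl 4-hydroxybenzoate, C3 carbinol by Jacobsen epoxidation and benzylic hydrogenolysis), the butenolide second, the catechol ring attached last.

Key step: step 10

Assumption: step 10 is written for the antipode of the chiral magnesium bisamide that delivers the 5S series, to be assigned by a test reaction because the sense of induction of this untested reagent cannot be derived from precedent; both antipodes are equally available.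

**Route**

Step 1
Reactants: 1 methyl 4-hydroxybenzoate; 2 3-chloro-3-methylbut-1-yne
Product: 3 methyl 4-[(2-methylbut-3-yn-2-yl)oxy]benzoate
Conditions: DBU, CuCl2·2H2O (cat.), MeCN, 0 °C to rt
Reagents that add atoms: none
Why: Copper-catalysed O-propargylation of the phenol by the tertiary propargylic chloride, a substitution that works well for electron-poor phenols and leaves the methyl ester untouched.

Step 2
Reactants: 3 methyl 4-[(2-methylbut-3-yn-2-yl)oxy]benzoate
Product: 5 methyl 2,2-dimethyl-2H-chromene-6-carboxylate, via allenylphenol 4 (not isolated)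
Conditions: o-dichlorobenzene, 180 °C
Reagents that add atoms: none
Why: Aromatic propargyl Claisen rearrangement, enolization to allenylphenol 4, a 1,5-hydrogen shift and oxa-6π electrocyclization should give the 2,2-dimethylchromene as a single regioisomer, because the two ortho positions of the para-substituted ring are equivalent.

Step 3
Reactants: 5 methyl 2,2-dimethyl-2H-chromene-6-carboxylate
Product: 6 methyl (3R,4R)-3,4-epoxy-2,2-dimethylchroman-6-carboxylate
Conditions: (R,R)-(salen)MnCl [salen = N,N'-bis(3,5-di-tert-butylsalicylidene)cyclohexane-1,2-diamine dianion] (4 mol %), 4-phenylpyridine N-oxide (cat.), aq. NaOCl (pH 11.3), CH2Cl2, 0 °C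
Reagents that add atoms: sodium hypochlorite, [Na+].[O-]Cl
Why: Jacobsen–Katsuki epoxidation, for which 2,2-dimethylchromenes with an electron-withdrawing group at C6 are a favoured substrate class; the (R,R)-diamine backbone of the oxomanganese salen species selects the olefin face and should set C3 and C4 as 3R,4R.

Step 4
Reactants: 6 methyl (3R,4R)-3,4-epoxy-2,2-dimethylchroman-6-carboxylate
Product: 7 methyl (3R)-3-hydroxy-2,2-dimethylchroman-6-carboxylate
Conditions: H2 (1 atm), 10% Pd/C, EtOAc, rt
Reagents that add atoms: none
Why: Palladium-catalysed hydrogenolysis cleaves only the benzylic C4–O bond of the epoxide, so C4 becomes CH2 while the C3–O bond and its R configuration are kept in the secondary alcohol.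

Step 5
Reactants: 7 methyl (3R)-3-hydroxy-2,2-dimethylchroman-6-carboxylate
Product: 8 methyl (3R)-3-(tert-butyldimethylsilyloxy)-2,2-dimethylchroman-6-carboxylate
Conditions: TBSOTf, 2,6-lutidine, CH2Cl2, 0 °C
Reagents that add atoms: tert-butyldimethylsilyl trifluoromethanesulfonate, CC(C)(C)[Si](C)(C)OS(=O)(=O)C(F)(F)F
Why: Silylation of the hindered secondary alcohol next to the quaternary C2 with the silyl triflate and a non-nucleophilic base protects it against the bases of steps 9 and 10.

Step 6
Reactants: 8 methyl (3R)-3-(tert-butyldimethylsilyloxy)-2,2-dimethylchroman-6-carboxylate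
Product: 9 [(3R)-3-(tert-butyldimethylsilyloxy)-2,2-dimethylchroman-6-yl]methanol
Conditions: LiAlH4, THF, 0 °C
Reagents that add atoms: none
Why: Hydride reduction of the aryl ester to the benzylic alcohol, to which the silyl ether and the chroman ring are inert.

Step 7
Reactants: 9 [(3R)-3-(tert-butyldimethylsilyloxy)-2,2-dimethylchroman-6-yl]methanol
Product: 10 (3R)-6-(bromomethyl)-3-(tert-butyldimethylsilyloxy)-2,2-dimethylchroman
Conditions: CBr4, PPh3, CH2Cl2, 0 °C; used crude after filtration
Reagents that add atoms: carbon tetrabromide, BrC(Br)(Br)Br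
Why: The Appel reaction converts the primary benzylic alcohol into the bromide under neutral conditions that leave the silyl ether intact, and the electron-rich bromide is used at once without chromatography.

Step 8
Reactants: 11 dimethyl 2-hydroxymalonate; 12 methoxyacetyl chloride
Product: 13 dimethyl 2-(methoxyacetoxy)malonate
Conditions: pyridine, CH2Cl2, 0 °C to rt
Reagents that add atoms: none
Why: O-Acylation of the secondary alcohol of the tartronate by the acid chloride, with pyridine as a base too weak to cause C-acylation.

Step 9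
Reactants: 13 dimethyl 2-(methoxyacetoxy)malonate; 10 (3R)-6-(bromomethyl)-3-(tert-butyldimethylsilyloxy)-2,2-dimethylchroman
Product: 15 dimethyl 2-{[(3R)-3-(tert-butyldimethylsilyloxy)-2,2-dimethylchroman-6-yl]methyl}-2-(methoxyacetoxy)malonate, via sodium enolate 14 (not isolated)
Conditions: 13 (1.2 equiv), NaH (1.1 equiv), THF/DMF, 0 °C; then 10 (1.0 equiv), 0 °C to rt
Reagents that add atoms: none
Why: SN2 alkylation of the stabilized malonate enolate 14 by a reactive benzylic bromide, as in the classical alkylations of acetoxymalonates, builds the quaternary carbon that becomes C5; the deficit of NaH relative to 13 ensures that no base able to enolize the methoxyacetate of 15 remains.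

Step 10
Reactants: 15 dimethyl 2-{[(3R)-3-(tert-butyldimethylsilyloxy)-2,2-dimethylchroman-6-yl]methyl}-2-(methoxyacetoxy)malonate
Product: 18 (5S)-5-{[(3R)-3-(tert-butyldimethylsilyloxy)-2,2-dimethylchroman-6-yl]methyl}-4-hydroxy-3-methoxy-5-(methoxycarbonyl)furan-2(5H)-one, via magnesium enolate 16 (not isolated), via magnesium tetronate 17 (not isolated)
Conditions: n-Bu2Mg (1.2 equiv), C2-symmetric bis(1-phenylethyl)amine (2.4 equiv, the enantiomer leading to the required 5S configuration), THF, reflux, then −78 °C; 15 added at −78 °C, then −78 to −40 °C; cold 1 M HCl work-up (amine recovered from the aqueous phase)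
Reagents that add atoms: none
Why: Proposed new method: the homochiral magnesium bisamide removes a proton from the methoxyacetate CH2 of 15, the only enolizable position, to give magnesium enolate 16 in which the divalent metal still carries one amide; the enolate carbon (C3) then adds to one of the two methoxycarbonyl groups on the future C5 through a closed transition state with magnesium bridging the enolate oxygen and the carbonyl oxygen under attack, and loss of methoxide followed by deprotonation at C3 gives magnesium tetronate 17, which the acidic work-up converts into 18. The closest known reactions are the Lacey–Dieckmann closure of alpha-acyloxy esters to tetronic acids with achiral amide bases and the enantioselective enolizations achieved with homochiral magnesium bisamides, while reagent-controlled desymmetrization of prochiral malonates is established for lactonization and reduction but not for a Claisen-type closure. The butenolide ring is closed 5-exo-trig by formation of the C3–C4 bond. The new stereocentre C5 is defined by which ester is attacked (the pro-R ester gives 5S), and this choice is controlled by the chiral amide on magnesium, since the chroman centre is six bonds away and gives no useful bias. The step needs group selectivity between two otherwise identical esters and nothing else: there is one enolizable site, all esters are methyl so that methoxide exchange is degenerate, magnesium and low temperature disfavour fragmentation of the enolate to methoxyketene, and the stabilized tetronate 17 is a sink that rules out retro-Claisen scrambling of C5, so the selection is kinetic. Because the product is a strong acid that would protonate any catalytic base, the chiral base is used in a stoichiometric amount and the amine is recovered by acid extraction.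

Step 11
Reactants: 18 (5S)-5-{[(3R)-3-(tert-butyldimethylsilyloxy)-2,2-dimethylchroman-6-yl]methyl}-4-hydroxy-3-methoxy-5-(methoxycarbonyl)furan-2(5H)-one
Product: 19 (5S)-5-{[(3R)-3-(tert-butyldimethylsilyloxy)-2,2-dimethylchroman-6-yl]methyl}-3-methoxy-5-(methoxycarbonyl)-4-(trifluoromethylsulfonyloxy)furan-2(5H)-one
Conditions: Tf2O, i-Pr2NEt, CH2Cl2, −78 °C
Reagents that add atoms: trifluoromethanesulfonic anhydride, O=S(=O)(OS(=O)(=O)C(F)(F)F)C(F)(F)F
Why: O-Sulfonylation of the ammonium tetronate at the C4 oxygen gives the vinylogous acyl triflate, the usual activation of tetronic acids for cross-coupling, without touching the quaternary C5.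

Step 12
Reactants: 19 (5S)-5-{[(3R)-3-(tert-butyldimethylsilyloxy)-2,2-dimethylchroman-6-yl]methyl}-3-methoxy-5-(methoxycarbonyl)-4-(trifluoromethylsulfonyloxy)furan-2(5H)-one; 20 3,4-bis(benzyloxy)phenylboronic acid
Product: 21 (5S)-4-[3,4-bis(benzyloxy)phenyl]-5-{[(3R)-3-(tert-butyldimethylsilyloxy)-2,2-dimethylchroman-6-yl]methyl}-3-methoxy-5-(methoxycarbonyl)furan-2(5H)-one
Conditions: Pd(OAc)2 (5 mol %), SPhos (10 mol %), K3PO4, toluene/H2O (10:1), 60 °C
Reagents that add atoms: none
Why: Suzuki–Miyaura coupling, in which oxidative addition of zerovalent palladium into the electron-poor C4–OTf bond, transmetalation from the aryl boronate and reductive elimination form the C4–aryl bond, the bulky biaryl phosphine being chosen for the hindered tetrasubstituted position.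

Step 13
Reactants: 21 (5S)-4-[3,4-bis(benzyloxy)phenyl]-5-{[(3R)-3-(tert-butyldimethylsilyloxy)-2,2-dimethylchroman-6-yl]methyl}-3-methoxy-5-(methoxycarbonyl)furan-2(5H)-one
Product: 22 (5S)-4-[3,4-bis(benzyloxy)phenyl]-5-{[(3R)-3-hydroxy-2,2-dimethylchroman-6-yl]methyl}-3-methoxy-5-(methoxycarbonyl)furan-2(5H)-one
Conditions: HF·pyridine, THF/pyridine, 0 °C to rt
Reagents that add atoms: none
Why: Fluoride-mediated desilylation cleaves the Si–O bond under mildly acidic conditions that do not affect the methyl ester, the lactone or the benzyl ethers.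

Step 14
Reactants: 22 (5S)-4-[3,4-bis(benzyloxy)phenyl]-5-{[(3R)-3-hydroxy-2,2-dimethylchroman-6-yl]methyl}-3-methoxy-5-(methoxycarbonyl)furan-2(5H)-one
Product: 23 (5S)-4-(3,4-dihydroxyphenyl)-5-{[(3R)-3-hydroxy-2,2-dimethylchroman-6-yl]methyl}-3-methoxy-5-(methoxycarbonyl)furan-2(5H)-one (CNP0289675.1)
Conditions: H2 (1 atm), 10% Pd/C, EtOAc/MeOH, rt
Reagents that add atoms: none
Why: Hydrogenolysis of the two benzyl ethers frees the catechol under neutral conditions, the tetrasubstituted conjugated butenolide double bond being too hindered to be reduced at 1 atm.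

**Compound list**

1 | methyl 4-hydroxybenzoate | COC(=O)c1ccc(O)cc1 | starting material
2 | 3-chloro-3-methylbut-1-yne | CC(C)(Cl)C#C | starting material
3 | methyl 4-[(2-methylbut-3-yn-2-yl)oxy]benzoate | COC(=O)c1ccc(OC(C)(C)C#C)cc1 | intermediate
4 | methyl 4-hydroxy-3-(3-methylbuta-1,2-dien-1-yl)benzoate (allenylphenol, not isolated) | COC(=O)c1ccc(O)c(C=C=C(C)C)c1 | intermediate
5 | methyl 2,2-dimethyl-2H-chromene-6-carboxylate | COC(=O)c1ccc2OC(C)(C)C=Cc2c1 | intermediate
6 | methyl (3R,4R)-3,4-epoxy-2,2-dimethylchroman-6-carboxylate | COC(=O)c1ccc2OC(C)(C)[C@@H]3O[C@@H]3c2c1 | intermediate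
7 | methyl (3R)-3-hydroxy-2,2-dimethylchroman-6-carboxylate | COC(=O)c1ccc2c(c1)C[C@@H](O)C(C)(C)O2 | intermediate
8 | methyl (3R)-3-(tert-butyldimethylsilyloxy)-2,2-dimethylchroman-6-carboxylate | COC(=O)c1ccc2c(c1)C[C@@H](O[Si](C)(C)C(C)(C)C)C(C)(C)O2 | intermediate
9 | [(3R)-3-(tert-butyldimethylsilyloxy)-2,2-dimethylchroman-6-yl]methanol | OCc1ccc2c(c1)C[C@@H](O[Si](C)(C)C(C)(C)C)C(C)(C)O2 | intermediate
10 | (3R)-6-(bromomethyl)-3-(tert-butyldimethylsilyloxy)-2,2-dimethylchroman | BrCc1ccc2c(c1)C[C@@H](O[Si](C)(C)C(C)(C)C)C(C)(C)O2 | intermediate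
11 | dimethyl 2-hydroxymalonate | COC(=O)C(O)C(=O)OC | starting material
12 | methoxyacetyl chloride | COCC(=O)Cl | starting material
13 | dimethyl 2-(methoxyacetoxy)malonate | COCC(=O)OC(C(=O)OC)C(=O)OC | intermediate
14 | sodium enolate of dimethyl 2-(methoxyacetoxy)malonate (not isolated) | COCC(=O)O[C-](C(=O)OC)C(=O)OC.[Na+] | intermediate
15 | dimethyl 2-{[(3R)-3-(tert-butyldimethylsilyloxy)-2,2-dimethylchroman-6-yl]methyl}-2-(methoxyacetoxy)malonate | COCC(=O)OC(Cc1ccc2c(c1)C[C@@H](O[Si](C)(C)C(C)(C)C)C(C)(C)O2)(C(=O)OC)C(=O)OC | intermediate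
16 | amidomagnesium enolate of the methoxyacetate of 15, amide = C2-symmetric bis(1-phenylethyl)amide, whose hand the structure does not show (not isolated) | COC=C(O[Mg]N(C(C)c1ccccc1)C(C)c1ccccc1)OC(Cc1ccc2c(c1)C[C@@H](O[Si](C)(C)C(C)(C)C)C(C)(C)O2)(C(=O)OC)C(=O)OC | intermediate
17 | methoxymagnesium salt of tetronic acid 18, 5S (not isolated) | COC(=O)[C@@]1(Cc2ccc3c(c2)C[C@@H](O[Si](C)(C)C(C)(C)C)C(C)(C)O3)OC(=O)C(OC)=C1O[Mg]OC | intermediate
18 | (5S)-5-{[(3R)-3-(tert-butyldimethylsilyloxy)-2,2-dimethylchroman-6-yl]methyl}-4-hydroxy-3-methoxy-5-(methoxycarbonyl)furan-2(5H)-one | COC(=O)[C@@]1(Cc2ccc3c(c2)C[C@@H](O[Si](C)(C)C(C)(C)C)C(C)(C)O3)OC(=O)C(OC)=C1O | intermediate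
19 | (5S)-5-{[(3R)-3-(tert-butyldimethylsilyloxy)-2,2-dimethylchroman-6-yl]methyl}-3-methoxy-5-(methoxycarbonyl)-4-(trifluoromethylsulfonyloxy)furan-2(5H)-one | COC(=O)[C@@]1(Cc2ccc3c(c2)C[C@@H](O[Si](C)(C)C(C)(C)C)C(C)(C)O3)OC(=O)C(OC)=C1OS(=O)(=O)C(F)(F)F | intermediate
20 | 3,4-bis(benzyloxy)phenylboronic acid | OB(O)c1ccc(OCc2ccccc2)c(OCc2ccccc2)c1 | starting material
21 | (5S)-4-[3,4-bis(benzyloxy)phenyl]-5-{[(3R)-3-(tert-butyldimethylsilyloxy)-2,2-dimethylchroman-6-yl]methyl}-3-methoxy-5-(methoxycarbonyl)furan-2(5H)-one | COC(=O)[C@@]1(Cc2ccc3c(c2)C[C@@H](O[Si](C)(C)C(C)(C)C)C(C)(C)O3)OC(=O)C(OC)=C1c1ccc(OCc2ccccc2)c(OCc2ccccc2)c1 | intermediate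
22 | (5S)-4-[3,4-bis(benzyloxy)phenyl]-5-{[(3R)-3-hydroxy-2,2-dimethylchroman-6-yl]methyl}-3-methoxy-5-(methoxycarbonyl)furan-2(5H)-one | COC(=O)[C@@]1(Cc2ccc3c(c2)C[C@@H](O)C(C)(C)O3)OC(=O)C(OC)=C1c1ccc(OCc2ccccc2)c(OCc2ccccc2)c1 | intermediate
23 | (5S)-4-(3,4-dihydroxyphenyl)-5-{[(3R)-3-hydroxy-2,2-dimethylchroman-6-yl]methyl}-3-methoxy-5-(methoxycarbonyl)furan-2(5H)-one | COC(=O)[C@@]1(Cc2ccc3c(c2)C[C@@H](O)C(C)(C)O3)OC(=O)C(OC)=C1c1ccc(O)c(O)c1 | target

**Step count and risks**

Total step count: 14. Longest linear sequence: 13 steps (steps 1–7 and 9–14); step 8 is a one-step side branch.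

Steps most likely to fail:

1. Step 10 (the proposed new method). The chiral amide on magnesium may discriminate poorly between the two ester groups. Enolization by the magnesium base may also be slow, so that the enolate fragments to methoxyketene and the tartronate alkoxide before it cyclizes. Fallback with known chemistry, setting out from 15: the closure is run as an ordinary Lacey–Dieckmann reaction with LiHMDS (2.2 equiv) in THF at −78 to 0 °C. This should give, without selection, tetronic acid 18 together with its C5 epimer, the (5R)-tetronic acid F1. Because the chroman centre is fixed, the two are diastereomers. They would be separated by preparative chromatography on a chiral stationary phase, if necessary after conversion into the triflates. The route is rejoined at 18.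

2. Step 12. Hydroxide or phosphate may attack the vinylogous acyl triflate at sulfur and return the tetronate. Oxidative addition and transmetalation at C4, which lies between the quaternary C5 and the C3 methoxy group, may be slow enough for protodeboronation of the electron-rich boronic acid to compete. Fallback, setting out from 18: the enol is converted with oxalyl bromide and catalytic DMF (CH2Cl2, 0 °C, 2,6-lutidine as acid scavenger) into the 4-bromobutenolide F2. This has a carbon–halogen bond that aqueous base cannot cleave. C5 is unchanged in space, and its descriptor becomes R only because bromine raises the rank of C4. F2 is then coupled with boronic acid 20 (PdCl2(dppf), Cs2CO3, dioxane/H2O, 80 °C), and the route is rejoined at 21.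

3. Step 9 (with the bromide of step 7). The electron-rich benzylic bromide may ionize and self-condense by Friedel–Crafts alkylation before it is captured. Residual base may also trigger premature, unselective cyclization of 15. Fallback, setting out from alcohol 9 and avoiding any benzylic halide:
 - MnO2 oxidation (CH2Cl2, rt) gives the aldehyde F3.
 - Knoevenagel condensation with dimethyl malonate (piperidine, AcOH, toluene, reflux with water removal) gives the arylidene malonate F4.
 - Hydrogenation of the activated double bond (H2, 10% Pd/C, EtOAc) gives the benzylmalonate F5.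
 - Deprotonation (NaH, THF) and oxygen transfer from 3-phenyl-2-(phenylsulfonyl)oxaziridine give the benzyltartronate F6.
 - Acylation of this tertiary alcohol with methoxyacetyl chloride 12 (pyridine, DMAP, CH2Cl2, reflux) rejoins the route at 15.

**Further compounds**

F1 | step 10 | (5R)-5-{[(3R)-3-(tert-butyldimethylsilyloxy)-2,2-dimethylchroman-6-yl]methyl}-4-hydroxy-3-methoxy-5-(methoxycarbonyl)furan-2(5H)-one | COC(=O)[C@]1(Cc2ccc3c(c2)C[C@@H](O[Si](C)(C)C(C)(C)C)C(C)(C)O3)OC(=O)C(OC)=C1O
F2 | step 12 | 4-bromo-5-{[(3R)-3-(tert-butyldimethylsilyloxy)-2,2-dimethylchroman-6-yl]methyl}-3-methoxy-5-(methoxycarbonyl)furan-2(5H)-one, C5 arranged as in 18 (descriptor 5R) | COC(=O)[C@@]1(Cc2ccc3c(c2)C[C@@H](O[Si](C)(C)C(C)(C)C)C(C)(C)O3)OC(=O)C(OC)=C1Br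
F3 | step 9 | (3R)-3-(tert-butyldimethylsilyloxy)-2,2-dimethylchroman-6-carbaldehyde | O=Cc1ccc2c(c1)C[C@@H](O[Si](C)(C)C(C)(C)C)C(C)(C)O2
F4 | step 9 | dimethyl 2-{[(3R)-3-(tert-butyldimethylsilyloxy)-2,2-dimethylchroman-6-yl]methylidene}malonate | COC(=O)C(=Cc1ccc2c(c1)C[C@@H](O[Si](C)(C)C(C)(C)C)C(C)(C)O2)C(=O)OC
F5 | step 9 | dimethyl 2-{[(3R)-3-(tert-butyldimethylsilyloxy)-2,2-dimethylchroman-6-yl]methyl}malonate | COC(=O)C(Cc1ccc2c(c1)C[C@@H](O[Si](C)(C)C(C)(C)C)C(C)(C)O2)C(=O)OC
F6 | step 9 | dimethyl 2-{[(3R)-3-(tert-butyldimethylsilyloxy)-2,2-dimethylchroman-6-yl]methyl}-2-hydroxymalonate | COC(=O)C(O)(Cc1ccc2c(c1)C[C@@H](O[Si](C)(C)C(C)(C)C)C(C)(C)O2)C(=O)OC
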